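**Plan**

- Retrosynthesis: the two silyl ethers are cut first, then the C1'–C7' bond (Suzuki–Miyaura), then ring C across both C7–C8 and O–C7 in one [4+1] disconnection.
- Enabling feature: C7 bears ring A and lies between the ring oxygen and C8, so it can arrive as a one-carbon benzylic sulfonium ylide. Ring B, its phenol oxygen and the C8–C9 unit form the matching ortho-quinone methide.
- Forward: a 2-(1-sulfonylalkyl)phenol (four steps from 5-bromo-o-vanillin) and a chiral benzylsulfonium salt (three steps) are joined in the annulation, which closes ring C, the only ring made. The C7'–C9' chain is then attached at C1' and both silyl groups are removed.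
- Stereochemistry: C7 comes from the C2-symmetric (2R,5R)-thiolanium group, made from (2S,5S)-hexane-2,5-diol by double inversion. C8 follows relative to C7 through the anti betaine and inverting ring closure (trans). The 7'E alkene comes from an E-alkenylboronate.

Key step: step 8

Assumption: the ylide of the (2R,5R)-thiolanium salt is taken to bond through the same face of its carbon as in the aldehyde epoxidations known for this sulfide, which corresponds to 7R here. If the opposite sense were found, the route would start from (2R,5R)-hexane-2,5-diol with no other change.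

Numbering: neolignan numbering (C7, C8, C9 on the ring A side; primed atoms on ring B; ring C is the dihydrofuran).

**Route**

Step 1
Reactants: 1 5-bromo-2-hydroxy-3-methoxybenzaldehyde
Product: 2 4-bromo-2-ethenyl-6-methoxyphenol
Conditions: Ph3PCH3Br (2.5 equiv), KOtBu (2.5 equiv), THF, 0 °C to rt
Reagents that add atoms: methyltriphenylphosphonium bromide, C[P+](c1ccccc1)(c1ccccc1)c1ccccc1.[Br-]
Why: Wittig methylenation; the first equivalent of ylide only deprotonates the phenol, and the phenoxide aldehyde still reacts with the non-stabilised ylide, as is routine for salicylaldehydes.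

Step 2
Reactants: 2 4-bromo-2-ethenyl-6-methoxyphenol
Product: 3 1-(5-bromo-2-hydroxy-3-methoxyphenyl)ethane-1,2-diol (racemic)
Conditions: OsO4 (2 mol %), NMO (1.3 equiv), acetone/H2O 4:1, 0 °C to rt
Reagents that add atoms: osmium tetroxide (catalytic oxygen carrier), O=[Os](=O)(=O)=O; N-methylmorpholine N-oxide, C[N+]1([O-])CCOCC1; water, O
Why: Upjohn dihydroxylation of a terminal styrene; the new centre is left racemic because it becomes planar in the methide of step 8.

Step 3
Reactants: 3 1-(5-bromo-2-hydroxy-3-methoxyphenyl)ethane-1,2-diol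
Product: 4 4-bromo-2-[2-(tert-butyldiphenylsilyloxy)-1-hydroxyethyl]-6-methoxyphenol (racemic)
Conditions: TBDPSCl (1.05 equiv), imidazole (2.2 equiv), CH2Cl2/DMF, −20 to 0 °C
Reagents that add atoms: tert-butyldiphenylsilyl chloride, CC(C)(C)[Si](Cl)(c1ccccc1)c1ccccc1
Why: Selective silylation; the bulky chlorosilane should take the unhindered primary hydroxyl in preference to the secondary benzylic hydroxyl and to the 2,6-disubstituted phenol, which is hydrogen-bonded to its methoxy neighbour.

Step 4
Reactants: 4 4-bromo-2-[2-(tert-butyldiphenylsilyloxy)-1-hydroxyethyl]-6-methoxyphenol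
Product: 5 4-bromo-2-[2-(tert-butyldiphenylsilyloxy)-1-(4-methylbenzenesulfonyl)ethyl]-6-methoxyphenol (racemic)
Conditions: p-TolSO2H (1.3 equiv), CH2Cl2, rt
Reagents that add atoms: p-toluenesulfinic acid, Cc1ccc(cc1)S(=O)O
Why: Acid-mediated SN1-type exchange through the ortho-hydroxybenzylic cation with S-capture by sulfinate, the standard preparation of 2-(1-sulfonylalkyl)phenols; the tert-butyldiphenylsilyl ether is chosen because it should tolerate the sulfinic acid.

Step 5
Reactants: 6 (2S,5S)-hexane-2,5-diol
Product: 7 (2S,5S)-hexane-2,5-diyl dimethanesulfonate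
Conditions: MsCl (2.4 equiv), Et3N (3 equiv), CH2Cl2, 0 °C
Reagents that add atoms: methanesulfonyl chloride, CS(=O)(=O)Cl
Why: O-Sulfonylation, which does not touch the C–O bonds and so keeps both centres.

Step 6
Reactants: 7 (2S,5S)-hexane-2,5-diyl dimethanesulfonate
Product: 8 (2R,5R)-2,5-dimethylthiolane
Conditions: Na2S·9H2O (1.2 equiv), DMSO, rt; distillation
Reagents that add atoms: sodium sulfide, [Na+].[Na+].[S-2]
Why: Double SN2 displacement by sulfide (5-exo-tet in the second event) inverts both secondary centres and should give the trans (2R,5R) sulfide.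

Step 7
Reactants: 8 (2R,5R)-2,5-dimethylthiolane; 9 3,4,5-trimethoxybenzyl bromide
Product: 10 (2R,5R)-2,5-dimethyl-1-(3,4,5-trimethoxybenzyl)thiolan-1-ium tetrafluoroborate
Conditions: AgBF4 (1.1 equiv), CH2Cl2, 0 °C to rt, dark
Reagents that add atoms: silver tetrafluoroborate, [Ag+].F[B-](F)(F)F
Why: S-Alkylation driven by precipitation of AgBr; the two sulfur lone pairs of the C2-symmetric sulfide are homotopic, so a single sulfonium salt is expected.

Step 8
Reactants: 5 4-bromo-2-[2-(tert-butyldiphenylsilyloxy)-1-(4-methylbenzenesulfonyl)ethyl]-6-methoxyphenol; 10 (2R,5R)-2,5-dimethyl-1-(3,4,5-trimethoxybenzyl)thiolan-1-ium tetrafluoroborate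
Product: 14 (2R,3S)-5-bromo-3-[(tert-butyldiphenylsilyloxy)methyl]-7-methoxy-2-(3,4,5-trimethoxyphenyl)-2,3-dihydro-1-benzofuran, via ortho-quinone methide 11 (not isolated), via sulfonium ylide 12 (not isolated), via anti betaine 13 (not isolated)
Conditions: 10 (1.5 equiv), Cs2CO3 (3 equiv), CH2Cl2/MeCN 1:1, −20 °C, 5 added over 2 h, then 0 °C
Reagents that add atoms: none
Why: Cs2CO3 deprotonates the phenol of 5, the phenoxide expels p-toluenesulfinate to give the ortho-quinone methide 11, and the same base reversibly deprotonates 10 to the ylide 12, whose carbon (C7) adds to the methide carbon (C8) with re-aromatisation of ring B to give the betaine 13, which closes by displacement of the sulfide at C7 by the phenoxide. The closest known reaction type is the carbonate-mediated [4+1] annulation of ortho-quinone methides from 2-(1-sulfonylalkyl)phenols with sulfonium ylides to trans-2,3-dihydrobenzofurans, together with the addition and ring-closure chemistry of chiral benzylsulfonium ylides used in asymmetric epoxidation and cyclopropanation; the benzylic ylide and the silyloxymethyl methide extend the reported scope but not the reaction type. Ring C closes in a 5-exo-tet O-alkylation with inversion at C7. C7 is controlled by the C2-symmetric (2R,5R)-thiolanium group, whose methyl groups shield one face of the ylide carbon during C7–C8 bond formation, and C8 is controlled relative to C7 by an open transition state in which the sulfonium group lies antiperiplanar to ring B and ring A avoids the C9 arm, giving the anti betaine and hence the trans ring. The step needs capture of 11 by the ylide to outrun tautomerisation of 11 to the enol ether, and C–C bond formation to outrun O-benzylation of the phenoxide; slow release of 11 at low temperature into an excess of 12 and the hindered 2,6-disubstituted phenoxide should secure this, and the aryl bromide and silyl ether are inert to carbonate.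

Step 9
Reactants: 14 (2R,3S)-5-bromo-3-[(tert-butyldiphenylsilyloxy)methyl]-7-methoxy-2-(3,4,5-trimethoxyphenyl)-2,3-dihydro-1-benzofuran; 15 (E)-2-[3-(tert-butyldimethylsilyloxy)prop-1-en-1-yl]-4,4,5,5-tetramethyl-1,3,2-dioxaborolane
Product: 16 (2R,3S)-5-[(E)-3-(tert-butyldimethylsilyloxy)prop-1-en-1-yl]-3-[(tert-butyldiphenylsilyloxy)methyl]-7-methoxy-2-(3,4,5-trimethoxyphenyl)-2,3-dihydro-1-benzofuran
Conditions: 15 (1.3 equiv), Pd(dppf)Cl2 (5 mol %), K2CO3 (3 equiv), 1,4-dioxane/H2O 5:1, 80 °C
Reagents that add atoms: none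
Why: Suzuki–Miyaura coupling of the aryl bromide at C1' with an alkenylboronate, which transfers the alkenyl group with retention of the E geometry; the mild aqueous carbonate should leave both silyl ethers and both ring stereocentres untouched.

Step 10
Reactants: 16 (2R,3S)-5-[(E)-3-(tert-butyldimethylsilyloxy)prop-1-en-1-yl]-3-[(tert-butyldiphenylsilyloxy)methyl]-7-methoxy-2-(3,4,5-trimethoxyphenyl)-2,3-dihydro-1-benzofuran
Product: 17 (−)-(7R,8S,7'E)-3,4,5,5'-tetramethoxy-4',7-epoxy-8,3'-neolign-7'-ene-9,9'-diol
Conditions: Bu4NF (3 equiv), THF, 0 °C to rt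
Reagents that add atoms: none
Why: Fluoride-mediated cleavage of both silyl ethers (Si–F bond formation as driving force) under conditions that affect neither the benzylic ether at C7, the alkene nor the stereocentres.

**Compound list**

1 | 5-bromo-2-hydroxy-3-methoxybenzaldehyde | COc1cc(Br)cc(C=O)c1O | starting material
2 | 4-bromo-2-ethenyl-6-methoxyphenol | COc1cc(Br)cc(C=C)c1O | intermediate
3 | 1-(5-bromo-2-hydroxy-3-methoxyphenyl)ethane-1,2-diol (racemic) | COc1cc(Br)cc(C(O)CO)c1O | intermediate
4 | 4-bromo-2-[2-(tert-butyldiphenylsilyloxy)-1-hydroxyethyl]-6-methoxyphenol (racemic) | COc1cc(Br)cc(C(O)CO[Si](c2ccccc2)(c3ccccc3)C(C)(C)C)c1O | intermediate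
5 | 4-bromo-2-[2-(tert-butyldiphenylsilyloxy)-1-(4-methylbenzenesulfonyl)ethyl]-6-methoxyphenol (racemic) | COc1cc(Br)cc(C(CO[Si](c2ccccc2)(c3ccccc3)C(C)(C)C)S(=O)(=O)c4ccc(C)cc4)c1O | intermediate
6 | (2S,5S)-hexane-2,5-diol | C[C@H](O)CC[C@H](C)O | starting material
7 | (2S,5S)-hexane-2,5-diyl dimethanesulfonate | C[C@H](OS(C)(=O)=O)CC[C@H](C)OS(C)(=O)=O | intermediate
8 | (2R,5R)-2,5-dimethylthiolane | C[C@@H]1CC[C@@H](C)S1 | intermediate
9 | 3,4,5-trimethoxybenzyl bromide | COc1cc(CBr)cc(OC)c1OC | starting material
10 | (2R,5R)-2,5-dimethyl-1-(3,4,5-trimethoxybenzyl)thiolan-1-ium tetrafluoroborate | C[C@@H]1CC[C@@H](C)[S+]1Cc2cc(OC)c(OC)c(OC)c2.F[B-](F)(F)F | intermediate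
11 | (E)-4-bromo-6-[2-(tert-butyldiphenylsilyloxy)ethylidene]-2-methoxycyclohexa-2,4-dien-1-one (ortho-quinone methide) | COC1=CC(Br)=C/C(=C\CO[Si](c2ccccc2)(c3ccccc3)C(C)(C)C)C1=O | intermediate
12 | (2R,5R)-2,5-dimethylthiolan-1-ium-1-yl (3,4,5-trimethoxyphenyl)methanide (sulfonium ylide) | C[C@@H]1CC[C@@H](C)[S+]1[CH-]c2cc(OC)c(OC)c(OC)c2 | intermediate
13 | 4-bromo-2-[(2S,3S)-1-(tert-butyldiphenylsilyloxy)-3-[(2R,5R)-2,5-dimethylthiolan-1-ium-1-yl]-3-(3,4,5-trimethoxyphenyl)propan-2-yl]-6-methoxyphenolate (anti betaine) | COc1cc([C@@H]([S+]2[C@H](C)CC[C@H]2C)[C@H](CO[Si](c4ccccc4)(c5ccccc5)C(C)(C)C)c3cc(Br)cc(OC)c3[O-])cc(OC)c1OC | intermediate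
14 | (2R,3S)-5-bromo-3-[(tert-butyldiphenylsilyloxy)methyl]-7-methoxy-2-(3,4,5-trimethoxyphenyl)-2,3-dihydro-1-benzofuran | COc1cc([C@@H]2Oc3c(OC)cc(Br)cc3[C@H]2CO[Si](c4ccccc4)(c5ccccc5)C(C)(C)C)cc(OC)c1OC | intermediate
15 | (E)-2-[3-(tert-butyldimethylsilyloxy)prop-1-en-1-yl]-4,4,5,5-tetramethyl-1,3,2-dioxaborolane | CC(C)(C)[Si](C)(C)OC/C=C/B1OC(C)(C)C(C)(C)O1 | starting material
16 | (2R,3S)-5-[(E)-3-(tert-butyldimethylsilyloxy)prop-1-en-1-yl]-3-[(tert-butyldiphenylsilyloxy)methyl]-7-methoxy-2-(3,4,5-trimethoxyphenyl)-2,3-dihydro-1-benzofuran | COc1cc([C@@H]2Oc3c(OC)cc(/C=C/CO[Si](C)(C)C(C)(C)C)cc3[C@H]2CO[Si](c4ccccc4)(c5ccccc5)C(C)(C)C)cc(OC)c1OC | intermediate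
17 | (−)-(7R,8S,7'E)-3,4,5,5'-tetramethoxy-4',7-epoxy-8,3'-neolign-7'-ene-9,9'-diol | COc1cc([C@@H]2Oc3c(OC)cc(/C=C/CO)cc3[C@H]2CO)cc(OC)c1OC | target

**Step count**

Total: 10 steps. Longest linear sequence: 7 steps (steps 1–4, 8, 9, 10); the sulfonium branch (steps 5–7) is three steps.

**Steps most likely to fail**

1. Step 8. The semi-stabilised benzylic ylide may discriminate poorly between its two faces, so that the trans product forms with eroded enantiomeric purity. Tautomerisation of the methide is a second loss channel, addressed by the slow-release protocol. Fallback: the absolute configuration is taken from a separation instead of from the sulfide. The fallback sets out from 9, which alkylates tetrahydrothiophene (AgBF4, CH2Cl2) to the achiral 1-(3,4,5-trimethoxybenzyl)thiolan-1-ium tetrafluoroborate F1. This salt is combined with 5 under the same Cs2CO3 protocol to give the racemic trans-dihydrobenzofuran F2. Preparative chromatography on an amylose tris(3,5-dimethylphenylcarbamate) stationary phase should then deliver the (2R,3S) enantiomer, and the route is rejoined at 14.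

2. Step 4. The silyl ether may be cleaved, or may migrate to the benzylic oxygen, while the benzylic hydroxyl is being ionised by the sulfinic acid. Fallback: the sulfone is installed before any silyl group is present. The fallback sets out from 3, which is treated with p-TolSO2H in THF/CH2Cl2 to give 4-bromo-2-[2-hydroxy-1-(4-methylbenzenesulfonyl)ethyl]-6-methoxyphenol F3. Its primary hydroxyl is then silylated (TBDPSCl, imidazole, CH2Cl2/DMF, −20 °C), and the route is rejoined at 5.

3. Step 3. Competing silylation of the phenol may give mixtures of mono- and bis-silyl ethers. Fallback: kinetic selection is replaced by exhaustive protection and selective unmasking. The fallback sets out from 3, which is silylated with excess TBDPSCl and imidazole in DMF on both the primary and the phenolic oxygen to give 1-[5-bromo-2-(tert-butyldiphenylsilyloxy)-3-methoxyphenyl]-2-(tert-butyldiphenylsilyloxy)ethan-1-ol F4. The aryl silyl ether alone is then cleaved with Cs2CO3 in DMF/H2O at rt, where phenoxide is the better leaving group, and the route is rejoined at 4.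

**Further compounds**

F1 | step 8 | 1-(3,4,5-trimethoxybenzyl)thiolan-1-ium tetrafluoroborate | COc1cc(C[S+]2CCCC2)cc(OC)c1OC.F[B-](F)(F)F
F2 | step 8 | trans-5-bromo-3-[(tert-butyldiphenylsilyloxy)methyl]-7-methoxy-2-(3,4,5-trimethoxyphenyl)-2,3-dihydro-1-benzofuran (racemate, both enantiomers) | COc1cc([C@@H]2Oc3c(OC)cc(Br)cc3[C@H]2CO[Si](c4ccccc4)(c5ccccc5)C(C)(C)C)cc(OC)c1OC.COc1cc([C@H]2Oc3c(OC)cc(Br)cc3[C@@H]2CO[Si](c4ccccc4)(c5ccccc5)C(C)(C)C)cc(OC)c1OC
F3 | step 4 | 4-bromo-2-[2-hydroxy-1-(4-methylbenzenesulfonyl)ethyl]-6-methoxyphenol (racemic) | COc1cc(Br)cc(C(CO)S(=O)(=O)c2ccc(C)cc2)c1O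
F4 | step 3 | 1-[5-bromo-2-(tert-butyldiphenylsilyloxy)-3-methoxyphenyl]-2-(tert-butyldiphenylsilyloxy)ethan-1-ol (racemic) | COc1cc(Br)cc(C(O)CO[Si](c2ccccc2)(c3ccccc3)C(C)(C)C)c1O[Si](c4ccccc4)(c5ccccc5)C(C)(C)C
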